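**Retrosynthetic overview**
1. The last bond made is O1–C2. After unmasking the B-ring catechol (bis-TBS ether), the target opens to the (E)-2',4',6'-trihydroxy-3'-(1,1-dimethylallyl)chalcone. A catalytic, site- and enantioselective oxa-Michael closure through the unhindered 6'-OH sets (2S) and the 6-substitution pattern.
2. Chalcone Cα=Cβ: Claisen–Schmidt condensation of 3-(1,1-dimethylallyl)phloroacetophenone with 3,4-bis(TBSO)benzaldehyde.
3. Aryl–CMe2 bond: aromatic Claisen shift of the 4-O-prenyl ether of phloroacetophenone (both ortho sites equivalent, para site blocked). The ether comes from a Mitsunobu C–O coupling with prenol.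
4. Ring order: rings A and B are bought. The dihydropyranone ring C is the only ring formed, in the final step.

The pseudo-enantiomer of the thiourea in step 5 is chosen so that the (2S) product is formed. This is checked on the first run by ECD, where (2S)-flavanones show a positive band near 330 nm and a negative band near 290 nm.

**Step 1**
Reactants: 1 2',4',6'-trihydroxyacetophenone (dried); 2 3-methylbut-2-en-1-ol (prenol)
Product: 3 1-[2,6-dihydroxy-4-(3-methylbut-2-enyloxy)phenyl]ethanone
Conditions: PPh3 (1.1 equiv), DIAD (1.1 equiv), THF, 0 °C → rt, 12 h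
Reagents that add atoms: none
Why: In this Mitsunobu etherification the 4-OH is the most acidic phenol and the only one not tied up in a hydrogen bond to the ketone, so it reacts first, and SN2 attack on the alkoxyphosphonium ion gives O-alkylation rather than the C-prenylation seen with prenyl halide and base.

**Step 2**
Reactants: 3 1-[2,6-dihydroxy-4-(3-methylbut-2-enyloxy)phenyl]ethanone
Product: 5 1-[2,4,6-trihydroxy-3-(2-methylbut-3-en-2-yl)phenyl]ethanone, via Claisen dienone 4 (not isolated)
Conditions: EtOH/H2O 4:1, Ar, sealed tube, 130 °C, 16 h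
Reagents that add atoms: none
Why: The water-accelerated aromatic Claisen [3,3] rearrangement inverts the allyl unit (O–CH2CH=CMe2 becomes C–CMe2CH=CH2), the two ortho positions are equivalent, the acetyl-blocked para position rules out a follow-up Cope shift, and dienone 4 simply tautomerises to the phenol.

**Step 3**
Reactants: 6 3,4-dihydroxybenzaldehyde
Product: 7 3,4-bis(tert-butyldimethylsilyloxy)benzaldehyde
Conditions: TBSCl (2.4 equiv), imidazole (5 equiv), DMF, rt, 4 h
Reagents that add atoms: tert-butyldimethylsilyl chloride, CC(C)(C)[Si](C)(C)Cl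
Why: Imidazole-promoted silyl ether formation removes the acidic catechol protons, which would otherwise turn the aldehyde into an unreactive phenoxide in step 4 and would speed racemisation of the flavanone in step 5.

**Step 4**
Reactants: 5 1-[2,4,6-trihydroxy-3-(2-methylbut-3-en-2-yl)phenyl]ethanone; 7 3,4-bis(tert-butyldimethylsilyloxy)benzaldehyde
Product: 9 (E)-3-[3,4-bis(tert-butyldimethylsilyloxy)phenyl]-1-[2,4,6-trihydroxy-3-(2-methylbut-3-en-2-yl)phenyl]prop-2-en-1-one, via aldol adduct 8 (not isolated)
Conditions: LiHMDS (5.0 equiv), THF, −78 → 0 °C; then 7 (1.1 equiv), −78 °C → rt, 18 h; poured into cold 1 M HCl; rapid chromatography on acid-washed silica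
Reagents that add atoms: none
Why: In this Claisen–Schmidt condensation (aldol addition, then E1cB loss of water) of the lithium triphenoxide-enolate, a protocol known for unprotected polyhydroxyacetophenones, the non-nucleophilic base leaves aryl silyl ethers and the vinyl group alone, conjugation gives the (E)-alkene, and strong base followed by a cold acid quench keeps the chalcone open.

**Step 5**
Reactants: 9 (E)-3-[3,4-bis(tert-butyldimethylsilyloxy)phenyl]-1-[2,4,6-trihydroxy-3-(2-methylbut-3-en-2-yl)phenyl]prop-2-en-1-one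
Product: 11 (2S)-2-(3,4-dihydroxyphenyl)-5,7-dihydroxy-6-(2-methylbut-3-en-2-yl)-2,3-dihydrochromen-4-one, via silylated flavanone 10 (not isolated)
Conditions: 1-[3,5-bis(trifluoromethyl)phenyl]-3-(6'-methoxycinchonan-9-yl)thiourea (10 mol%; 9-epi-quinidine or 9-epi-quinine series, chosen for the configuration of 10), PhMe (0.05 M), −20 °C, 48–72 h to full conversion; then THF, Et3N·3HF (3 equiv), 0 °C → rt, 3 h; work-up at pH 4–5
Reagents that add atoms: none
Why: Proposed new method: a site- and enantioselective 6-endo-trig intramolecular oxa-Michael closure of an unactivated, A-ring-unprotected 2',4',6'-trihydroxychalcone under bifunctional amine–thiourea catalysis, in which the quinuclidine nitrogen acts as general base on the only unhindered ortho-phenol (6'-OH), the thiourea N–H pair binds the carbonyl oxygen and the developing enolate, and the tert-alkyl-buttressed 2'-OH···O=C hydrogen bond locks the enone, lowers its LUMO in place of the removable ester needed in known substrates and points the β-carbon at the 6'-oxygen, so that one enone face is attacked to set C2 as (S) and the 6-substituted isomer forms; the retained 5-OH···O=C chelate makes closure exergonic, the low temperature, apolar solvent and silylated 4'-oxygen suppress the retro-reaction that racemises flavanones, and the acidic fluoride quench switches the amine off before routine Si–O cleavage unmasks the catechol without touching C2; the closest known reaction types are the cinchona–thiourea-catalysed oxa-Michael cyclisation of α-alkoxycarbonyl-activated 2'-hydroxychalcones followed by decarboxylation, and the enzymatic chalcone isomerase cyclisation.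

**Compound list**
1 | 2',4',6'-trihydroxyacetophenone (phloroacetophenone) | CC(=O)c1c(O)cc(O)cc1O | starting material
2 | 3-methylbut-2-en-1-ol (prenol) | CC(C)=CCO | starting material
3 | 1-[2,6-dihydroxy-4-(3-methylbut-2-enyloxy)phenyl]ethanone | CC(=O)c1c(O)cc(OCC=C(C)C)cc1O | intermediate
4 | 4-acetyl-3,5-dihydroxy-6-(2-methylbut-3-en-2-yl)cyclohexa-2,4-dien-1-one (Claisen dienone, racemic, not isolated) | CC(=O)C1=C(O)C(C(C)(C)C=C)C(=O)C=C1O | intermediate
5 | 1-[2,4,6-trihydroxy-3-(2-methylbut-3-en-2-yl)phenyl]ethanone | CC(=O)c1c(O)cc(O)c(C(C)(C)C=C)c1O | intermediate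
6 | 3,4-dihydroxybenzaldehyde | O=Cc1ccc(O)c(O)c1 | starting material
7 | 3,4-bis(tert-butyldimethylsilyloxy)benzaldehyde | O=Cc1ccc(O[Si](C)(C)C(C)(C)C)c(O[Si](C)(C)C(C)(C)C)c1 | intermediate
8 | 3-[3,4-bis(tert-butyldimethylsilyloxy)phenyl]-3-hydroxy-1-[2,4,6-trihydroxy-3-(2-methylbut-3-en-2-yl)phenyl]propan-1-one (racemic aldol adduct, present as its lithium salt, not isolated) | C=CC(C)(C)c1c(O)cc(O)c(C(=O)CC(O)c2ccc(O[Si](C)(C)C(C)(C)C)c(O[Si](C)(C)C(C)(C)C)c2)c1O | intermediate
9 | (E)-3-[3,4-bis(tert-butyldimethylsilyloxy)phenyl]-1-[2,4,6-trihydroxy-3-(2-methylbut-3-en-2-yl)phenyl]prop-2-en-1-one | C=CC(C)(C)c1c(O)cc(O)c(C(=O)/C=C/c2ccc(O[Si](C)(C)C(C)(C)C)c(O[Si](C)(C)C(C)(C)C)c2)c1O | intermediate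
10 | (2S)-2-[3,4-bis(tert-butyldimethylsilyloxy)phenyl]-5,7-dihydroxy-6-(2-methylbut-3-en-2-yl)-2,3-dihydrochromen-4-one (not isolated) | C=CC(C)(C)c1c(O)cc2c(c1O)C(=O)C[C@@H](c1ccc(O[Si](C)(C)C(C)(C)C)c(O[Si](C)(C)C(C)(C)C)c1)O2 | intermediate
11 | (2S)-2-(3,4-dihydroxyphenyl)-5,7-dihydroxy-6-(2-methylbut-3-en-2-yl)-2,3-dihydrochromen-4-one, (2S)-6-(1,1-dimethylallyl)eriodictyol | C=CC(C)(C)c1c(O)cc2c(c1O)C(=O)C[C@@H](c1ccc(O)c(O)c1)O2 | target

**Step count**
Total steps: 5 (step 5 is a one-pot, two-stage operation). Longest linear sequence: 4 (steps 1, 2, 4, 5).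

**Three steps most likely to fail**

Step 5 (the new step). The risks are:
- a racemic background closure;
- capture of the amine by the acidic 4'-OH;
- some closure through the 2'-OH, giving the 8-isomer;
- an unknown sense of induction.

The fallback uses known chemistry and sets out from 9. Classical base-catalysed cyclisation (NaOAc, EtOH, 60 °C) followed by chromatographic removal of the 8-substituted isomer gives the racemic 6-substituted flavanone bis-silyl ether F1. Preparative HPLC or SFC on an amylose tris(3,5-dimethylphenylcarbamate) phase splits this into 10 and the (2R)-flavanone bis-silyl ether F2. F2 is re-equilibrated to F1 under the same NaOAc conditions and recycled. The route is rejoined at 10, which is desilylated as in the second stage of step 5.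

Step 4. The tetra-lithiated form of 5 may be insoluble or sluggish, and silyl groups may migrate to the A-ring phenoxides. The fallback sets out from 5 and cuts the charge load by masking two phenols.
- MOMCl (2.2 equiv) and iPr2NEt in CH2Cl2 at 0 °C leave only the hindered, chelated 2-OH free. This gives the 2-hydroxy-4,6-bis(methoxymethoxy)-3-(1,1-dimethylallyl)acetophenone F3.
- Its dianion (LiHMDS, 2.3 equiv, THF) adds to 7 to give the bis-MOM aldol adduct F4, which loses water in the flask to the bis-MOM chalcone F5.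
- HCl in MeOH/THF at 40 °C cleaves the two acetals, while the acid-tolerant aryl silyl ethers and the monosubstituted alkene stay intact. The route is rejoined at 9.

Step 2. The risks are solvolytic loss of the prenyl group, abnormal Claisen isomerisation, and addition of an ortho-phenol to the vinyl group (2,3,3-trimethyldihydrobenzofuran). The fallback sets out from 3 and replaces the free-phenol rearrangement by a trap-and-release sequence.
- Heating 3 with Ac2O and NaOAc in N,N-diethylaniline (sealed, 190 °C) first gives the 2,6-diacetoxy prenyl ether F6.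
- F6 rearranges through the diacetoxy dienone F7 to the 4-hydroxy diacetate F8, which is acetylated as it forms. The product is the 2,4,6-triacetoxy-3-(1,1-dimethylallyl)acetophenone F9, in which no free phenol sits next to the alkene.
- K2CO3 in MeOH at 0 °C to rt removes the three acetates. The route is rejoined at 5.

**Further compounds**
F1 | step 5 | rac-2-[3,4-bis(tert-butyldimethylsilyloxy)phenyl]-5,7-dihydroxy-6-(2-methylbut-3-en-2-yl)-2,3-dihydrochromen-4-one | C=CC(C)(C)c1c(O)cc2c(c1O)C(=O)CC(c1ccc(O[Si](C)(C)C(C)(C)C)c(O[Si](C)(C)C(C)(C)C)c1)O2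
F2 | step 5 | (2R)-2-[3,4-bis(tert-butyldimethylsilyloxy)phenyl]-5,7-dihydroxy-6-(2-methylbut-3-en-2-yl)-2,3-dihydrochromen-4-one | C=CC(C)(C)c1c(O)cc2c(c1O)C(=O)C[C@H](c1ccc(O[Si](C)(C)C(C)(C)C)c(O[Si](C)(C)C(C)(C)C)c1)O2
F3 | step 4 | 1-[2-hydroxy-4,6-bis(methoxymethoxy)-3-(2-methylbut-3-en-2-yl)phenyl]ethanone | CC(=O)c1c(OCOC)cc(OCOC)c(C(C)(C)C=C)c1O
F4 | step 4 | 3-[3,4-bis(tert-butyldimethylsilyloxy)phenyl]-3-hydroxy-1-[2-hydroxy-4,6-bis(methoxymethoxy)-3-(2-methylbut-3-en-2-yl)phenyl]propan-1-one (racemic) | C=CC(C)(C)c1c(OCOC)cc(OCOC)c(C(=O)CC(O)c2ccc(O[Si](C)(C)C(C)(C)C)c(O[Si](C)(C)C(C)(C)C)c2)c1O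
F5 | step 4 | (E)-3-[3,4-bis(tert-butyldimethylsilyloxy)phenyl]-1-[2-hydroxy-4,6-bis(methoxymethoxy)-3-(2-methylbut-3-en-2-yl)phenyl]prop-2-en-1-one | C=CC(C)(C)c1c(OCOC)cc(OCOC)c(C(=O)/C=C/c2ccc(O[Si](C)(C)C(C)(C)C)c(O[Si](C)(C)C(C)(C)C)c2)c1O
F6 | step 2 | 2-acetyl-5-(3-methylbut-2-enyloxy)-1,3-phenylene diacetate | CC(=O)Oc1cc(OCC=C(C)C)cc(OC(C)=O)c1C(C)=O
F7 | step 2 | 4-acetyl-3,5-diacetoxy-6-(2-methylbut-3-en-2-yl)cyclohexa-2,4-dien-1-one (racemic) | CC(=O)OC1=C(C(C)=O)C(OC(C)=O)=CC(=O)C1C(C)(C)C=C
F8 | step 2 | 2-acetyl-5-hydroxy-4-(2-methylbut-3-en-2-yl)-1,3-phenylene diacetate | CC(=O)Oc1cc(O)c(C(C)(C)C=C)c(OC(C)=O)c1C(C)=O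
F9 | step 2 | 1-[2,4,6-triacetoxy-3-(2-methylbut-3-en-2-yl)phenyl]ethanone | CC(=O)Oc1cc(OC(C)=O)c(C(C)(C)C=C)c(OC(C)=O)c1C(C)=O
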